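All runs were computed for an exercise.

Of the starting material charged on Thursday, 59.3% was left at 3.00 min, beside 38.4% of target, so the two together account for 97.7% of the charge.

- Thursday's: starting material 0.050 M; second substrate 0.025 M; partner 0.30 M; free catalyst 55 µM; run made earlier
- flask: starting material 0.050 M; second substrate 0.0250 M; partner 0.150 M; free catalyst 55 µM; time 15 min

Thursday's run (percent of the starting material charged)

| time / min | target / % | starting material / % |
|---|---|---|
| 0.250 | 4.3 | 96.8 |
| 0.417 | 5.7 | 95.7 |
| 0.667 | 9.9 | 88.2 |
| 1.00 | 15.2 | 84.1 |
| 2.00 | 27.3 | 72.2 |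
| 3.00 | 38.4 | 59.3 |

(readings scatter by 1 percentage point)



1. amount of target in percent of the starting material charged, at 3.0 min, 8.0 min and 15 min

Thursday's leftover, read as a pseudo-first-order loss, gives a constant of 0.174 min⁻¹. The reckoning made here takes that constant as proportional to c(partner), the concentration that differs between the two flasks, and so carries the constant per unit of c(partner), 0.00968 M⁻¹ s⁻¹. The new flask has half Thursday's c(partner), so its constant is 0.0871 min⁻¹. With c(partner) held at its charge and each loss counted as target, this reckoning gives the new flask 23.0% of target at 3.0 min, 50.2% at 8.0 min and 72.9% at 15 min.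

The forecast differs, with 25%, 44% and 49%, on the ground that “target should stop near 50%”.

The new flask gives 22.5%, 45.9% and 60.8% of target.

    starting material + free catalyst ⇌ catalyst intermediate A (K = 12.0 M⁻¹, k = 140 M⁻¹ s⁻¹)
    partner + catalyst intermediate A → free catalyst + target (k = 48.0 M⁻¹ s⁻¹)
    second substrate + free catalyst ⇌ catalyst intermediate B (K = 1800 M⁻¹, k = 100 M⁻¹ s⁻¹)
    partner + catalyst intermediate B → free catalyst + second product (k = 27.0 M⁻¹ s⁻¹)
    starting material + target → side product (k = 0.00490 M⁻¹ s⁻¹)
    target ⇌ isomer of the product (K = 0.420, k = 4.40 × 10⁻⁴ s⁻¹)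

Worked back from the new flask's leftover of 21% at 15.0 min, on the charged c(partner), the constant per unit of c(partner) comes to 0.0117 M⁻¹ s⁻¹, above the 0.00968 M⁻¹ s⁻¹ read from Thursday's run. Over the same run, the rate at which starting material takes free catalyst, over the rate at which second substrate takes it (forward steps alone), rises from 2.8 at the start to 18 at 15.0 min, with second substrate down to 3.2% of its charge and free catalyst up from 54.2% at 1.50 min to 89.0% of the catalyst.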